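## Retrosynthetic overview

1. Ring A (C1–C6) is opened at C1–C2. Its 2-methylidenecyclohexan-1-ol unit has sp2 C1, which carries the exocyclic CH2 and sits next to the spiro carbon C6, bonded directly to the carbinol carbon C2. This is the retron of an intramolecular alkenylchromium/aldehyde addition of an enol-triflate aldehyde.
2. The enol triflate comes from a C1 methyl ketone. The trans C8–Br/C9–Cl pair of ring B comes from a bromolactone in which the carboxyl carbon on C6 (the future C1) delivers oxygen to C9 and so fixes C6/C8/C9; chloride then replaces oxygen with retention.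
3. Ring B and the spiro carbon C6 come from a catalytic enantioselective Diels–Alder reaction of isoprene with a 2-substituted acrolein.
4. Quaternary C5 comes from SN1 alkylation of a silyl ketene acetal by a β-bromo tertiary chloride whose C4–Br centre derives from D-allylglycine.
5. Order of ring formation: ring B (Diels–Alder), a temporary lactone bridge (made and opened again), ring A (key step).

Key step: step 15

Remark: locants in the text are the spiro[5.5]undecane locants of the target (ring A: C1–C6 with C1=CH2, C2–OH, C4–Br, C5 gem-dimethyl; ring B: C6–C11 with C8–Br and C9–Cl/CH3) and are used for the same atoms in all precursors; the numbered starting materials are assumed to be purchased.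

## Route

Step 1
Reactants: 1 D-allylglycine, (2R)-2-aminopent-4-enoic acid
Product: 2 (2R)-2-bromopent-4-enoic acid
Conditions: NaNO2, KBr, 2.5 M H2SO4, −5 to 0 °C
Reagents that add atoms: potassium bromide, [K+].[Br-]
Why: Diazotisation–bromide substitution of an α-amino acid goes with net retention (double inversion through the α-lactone), so the (R) centre of 1 becomes the (R) C–Br centre that is carried unchanged to C4 of the target.

Step 2
Reactants: 2 (2R)-2-bromopent-4-enoic acid
Product: 3 methyl (2R)-2-bromopent-4-enoate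
Conditions: MeOH, H2SO4 (cat.), 40 °C
Reagents that add atoms: methanol, CO
Why: Fischer esterification; the acidic medium should not epimerise the α-bromo centre.

Step 3
Reactants: 3 methyl (2R)-2-bromopent-4-enoate
Product: 4 (3R)-3-bromo-2-methylhex-5-en-2-ol
Conditions: MeMgBr (2.3 equiv), Et2O, −78 to −10 °C; aqueous work-up
Reagents that add atoms: methylmagnesium bromide, C[Mg]Br
Why: Double Grignard addition to the ester gives the tertiary carbinol (future C5 with both methyl groups) without touching the C–Br centre; low temperature suppresses enolisation of the α-bromo ester and closure of the bromohydrin alkoxide to an epoxide.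

Step 4
Reactants: 4 (3R)-3-bromo-2-methylhex-5-en-2-ol
Product: 5 (4R)-4-bromo-5-chloro-5-methylhex-1-ene
Conditions: conc. HCl/ZnCl2 (Lucas reagent), CH2Cl2, 0 °C
Reagents that add atoms: hydrogen chloride, Cl
Why: SN1 chlorodehydroxylation of a tertiary alcohol; the carbinol carbon is not stereogenic and the neighbouring bromine can only bridge and be re-opened at the tertiary carbon, so C4 keeps its configuration.

Step 5
Reactants: 5 (4R)-4-bromo-5-chloro-5-methylhex-1-ene; 6 1-(tert-butyldimethylsilyloxy)-1-methoxyethene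
Product: 7 methyl (4R)-4-bromo-3,3-dimethylhept-6-enoate
Conditions: 6 (1.5 equiv), ZnCl2 (0.5 equiv), CH2Cl2, −20 °C to rt
Reagents that add atoms: none
Why: Lewis-acid-promoted SN1 α-tert-alkylation of a silyl ketene acetal: ZnCl2 ionises the tertiary chloride with bromine participation and the ketene acetal attacks the tertiary carbon, which creates quaternary C5 while the C4–Br bond and its configuration stay intact.

Step 6
Reactants: 7 methyl (4R)-4-bromo-3,3-dimethylhept-6-enoate
Product: 8 (4R)-4-bromo-3,3-dimethylhept-6-enal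
Conditions: DIBAL-H (1.1 equiv), CH2Cl2, −78 °C; Rochelle salt
Reagents that add atoms: none
Why: Partial ester reduction with DIBAL-H at −78 °C should stop at the tetrahedral aluminium hemiacetal of this hindered ester, which gives the aldehyde on work-up.

Step 7
Reactants: 8 (4R)-4-bromo-3,3-dimethylhept-6-enal
Product: 9 (4R)-4-bromo-3,3-dimethyl-2-methylidenehept-6-enal
Conditions: 37% aq. HCHO, pyrrolidine (10 mol%), propionic acid (10 mol%), i-PrOH, 45 °C
Reagents that add atoms: formaldehyde, C=O
Why: Amine-catalysed Mannich-type α-methylenation of the aldehyde with formaldehyde gives the 2-substituted acrolein; the neopentyl-type C–Br is too hindered for competing intramolecular enamine alkylation.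

Step 8
Reactants: 9 (4R)-4-bromo-3,3-dimethyl-2-methylidenehept-6-enal; 10 isoprene
Product: 11 (1R)-1-[(3R)-3-bromo-2-methylhex-5-en-2-yl]-4-methylcyclohex-3-ene-1-carbaldehyde
Conditions: isoprene (5 equiv), (R)-o-tolyl-CBS oxazaborolidinium triflimide (20 mol%), CH2Cl2, −78 to −40 °C
Reagents that add atoms: none
Why: Oxazaborolidinium-catalysed Diels–Alder reaction of a 2-substituted acrolein with isoprene closes ring B with "para" orientation (ring methyl 1,4 to the new quaternary carbon), and the catalyst rather than the remote C4 centre selects the enal face so that the future spiro carbon C6 forms as (1R); the catalyst antipode is assigned by analogy with 2-alkylacroleins.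

Step 9
Reactants: 11 (1R)-1-[(3R)-3-bromo-2-methylhex-5-en-2-yl]-4-methylcyclohex-3-ene-1-carbaldehyde
Product: 12 (1R)-1-[(3R)-3-bromo-2-methylhex-5-en-2-yl]-4-methylcyclohex-3-ene-1-carboxylic acid
Conditions: NaClO2, NaH2PO4, 2-methyl-2-butene, t-BuOH/H2O, 0 °C to rt
Reagents that add atoms: sodium chlorite, [Na+].[O-]Cl=O
Why: Pinnick oxidation converts the α-quaternary aldehyde into the acid without touching the alkenes or C–Br, because 2-methyl-2-butene scavenges the hypochlorite.

Step 10
Reactants: 12 (1R)-1-[(3R)-3-bromo-2-methylhex-5-en-2-yl]-4-methylcyclohex-3-ene-1-carboxylic acid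
Product: 13 (1S,4R,6S)-6-bromo-4-[(3R)-3-bromo-2-methylhex-5-en-2-yl]-1-methyl-2-oxabicyclo[2.2.2]octan-3-one
Conditions: NBS (1.05 equiv), MeCN, 0 °C, dark
Reagents that add atoms: N-bromosuccinimide, O=C1CCC(=O)N1Br
Why: Bromolactonisation: with the bulky tert-alkyl group equatorial the carboxyl group is axial and adds across the ring to the tertiary alkene carbon C9 (Markovnikov) anti to bromine, so O–C9 is cis to the carboxyl carbon and Br–C8 trans to it, which is the C6/C8/C9 relative configuration of the target; the trisubstituted ring alkene should react much faster than the monosubstituted vinyl group.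

Step 11
Reactants: 13 (1S,4R,6S)-6-bromo-4-[(3R)-3-bromo-2-methylhex-5-en-2-yl]-1-methyl-2-oxabicyclo[2.2.2]octan-3-one
Product: 15 1-[(1R,3S,4S)-3-bromo-1-[(3R)-3-bromo-2-methylhex-5-en-2-yl]-4-hydroxy-4-methylcyclohexyl]ethan-1-one, via bicyclic hemiketal 14 (not isolated)
Conditions: MeLi (1.1 equiv), THF, −78 °C; H2O quench
Reagents that add atoms: methyllithium, [Li]C
Why: Mono-addition of methyllithium to a lactone: the tetrahedral lithium hemiketal is stable at −78 °C and opens only on work-up, giving the methyl ketone (C1 with its future methylidene carbon) and freeing the C9 tertiary alcohol.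

Step 12
Reactants: 15 1-[(1R,3S,4S)-3-bromo-1-[(3R)-3-bromo-2-methylhex-5-en-2-yl]-4-hydroxy-4-methylcyclohexyl]ethan-1-one
Product: 16 1-[(1R,3S,4S)-3-bromo-1-[(3R)-3-bromo-2-methylhex-5-en-2-yl]-4-chloro-4-methylcyclohexyl]ethan-1-one
Conditions: HCl (gas), ZnCl2 (0.2 equiv), CH2Cl2, 0 °C
Reagents that add atoms: hydrogen chloride, Cl
Why: SN1 substitution of the tertiary alcohol by chloride with anchimeric assistance of the vicinal trans bromine: the bromine-bridged cation should be opened by chloride at tertiary C9 anti to bromine, that is with net retention, giving the trans-diequatorial Br/Cl pair.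

Step 13
Reactants: 16 1-[(1R,3S,4S)-3-bromo-1-[(3R)-3-bromo-2-methylhex-5-en-2-yl]-4-chloro-4-methylcyclohexyl]ethan-1-one
Product: 17 1-[(1R,3S,4S)-3-bromo-1-[(3R)-3-bromo-2-methylhex-5-en-2-yl]-4-chloro-4-methylcyclohexyl]ethenyl trifluoromethanesulfonate
Conditions: KHMDS (1.1 equiv), THF, −78 °C; PhNTf2
Reagents that add atoms: N-phenylbis(trifluoromethanesulfonimide), O=S(=O)(N(c1ccccc1)S(=O)(=O)C(F)(F)F)C(F)(F)F
Why: Kinetic deprotonation of the only enolisable position (the acetyl CH3) and O-sulfonylation gives the 1,1-disubstituted enol triflate; the equatorial ring halides have no antiperiplanar hydrogen and no backside access, so E2 and intramolecular alkylation should be slow at −78 °C.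

Step 14
Reactants: 17 1-[(1R,3S,4S)-3-bromo-1-[(3R)-3-bromo-2-methylhex-5-en-2-yl]-4-chloro-4-methylcyclohexyl]ethenyl trifluoromethanesulfonate
Product: 19 (3R)-3-bromo-4-[(1R,3S,4S)-3-bromo-4-chloro-4-methyl-1-{1-[(trifluoromethanesulfonyl)oxy]ethenyl}cyclohexyl]-4-methylpentanal, via terminal diol 18 (not isolated)
Conditions: OsO4 (2 mol%), NaIO4 (4 equiv), 2,6-lutidine, dioxane/H2O 3:1, rt
Reagents that add atoms: osmium tetroxide (catalytic oxygen transfer), O=[Os](=O)(=O)=O; sodium periodate (terminal oxidant), [Na+].[O-][I](=O)(=O)=O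
Why: Lemieux–Johnson oxidative cleavage (dihydroxylation, then periodate) should take place at the electron-rich monosubstituted alkene and leave the electron-poor enol triflate untouched, unmasking the C2 aldehyde.

Step 15
Reactants: 19 (3R)-3-bromo-4-[(1R,3S,4S)-3-bromo-4-chloro-4-methyl-1-{1-[(trifluoromethanesulfonyl)oxy]ethenyl}cyclohexyl]-4-methylpentanal
Product: 21 (2R,4R,6S,8S,9S)-4,8-dibromo-9-chloro-5,5,9-trimethyl-1-methylidenespiro[5.5]undecan-2-ol, via alkenylchromium(III) dichloride 20 (not isolated)
Conditions: CrCl2 (6 equiv), NiCl2 (2 mol%), DMF (0.01 M), rt; aqueous work-up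
Reagents that add atoms: none
Why: Ni(0), formed from NiCl2 and CrCl2, inserts into the C1–OTf bond, transmetalation to Cr(III) gives the alkenylchromium 20, and its C1–Cr σ-bond adds to the tethered C2 aldehyde (intramolecular Nozaki–Hiyama–Kishi reaction); the closest known reaction type is the Ni/Cr-mediated coupling of 2-triflyloxy-1-alkenes with aldehydes to 2-methylidene carbinols. Ring A closes in the 6-exo-trig mode (C1 onto the carbonyl carbon C2, oxygen outside the ring), helped by the two quaternary carbons C5 and C6 in the tether, which favour the folded conformer. The only new stereocentre, C2, should be set by 1,3-induction from C4 in a chair-like transition state: C4–Br is equatorial and the chromium-bound oxygen pseudo-axial, because an equatorial O–Cr would lie in the plane of the exocyclic alkene and clash with its cis hydrogen and the chromium ligand sphere (A1,3 strain), which places OH trans to Br (2R). The step needs chemoselectivity for the C(sp2)–OTf bond over three C(sp3)–halogen bonds and over β-elimination of HBr from the β-bromo aldehyde; oxidative addition of Ni(0) to the enol triflate is much faster than to unactivated alkyl halides, CrCl2 alone does not reduce such halides at rt, and the medium is not basic. The position of the exocyclic alkene is fixed by the triflate, so no alkene isomers can arise.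

## Compound list

1 | D-allylglycine, (2R)-2-aminopent-4-enoic acid | C=CC[C@@H](N)C(=O)O | starting material
2 | (2R)-2-bromopent-4-enoic acid | C=CC[C@@H](Br)C(=O)O | intermediate
3 | methyl (2R)-2-bromopent-4-enoate | C=CC[C@@H](Br)C(=O)OC | intermediate
4 | (3R)-3-bromo-2-methylhex-5-en-2-ol | C=CC[C@@H](Br)C(C)(C)O | intermediate
5 | (4R)-4-bromo-5-chloro-5-methylhex-1-ene | C=CC[C@@H](Br)C(C)(C)Cl | intermediate
6 | 1-(tert-butyldimethylsilyloxy)-1-methoxyethene | COC(=C)O[Si](C)(C)C(C)(C)C | starting material
7 | methyl (4R)-4-bromo-3,3-dimethylhept-6-enoate | COC(=O)CC(C)(C)[C@H](Br)CC=C | intermediate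
8 | (4R)-4-bromo-3,3-dimethylhept-6-enal | O=CCC(C)(C)[C@H](Br)CC=C | intermediate
9 | (4R)-4-bromo-3,3-dimethyl-2-methylidenehept-6-enal | C=C(C=O)C(C)(C)[C@H](Br)CC=C | intermediate
10 | isoprene, 2-methylbuta-1,3-diene | C=CC(C)=C | starting material
11 | (1R)-1-[(3R)-3-bromo-2-methylhex-5-en-2-yl]-4-methylcyclohex-3-ene-1-carbaldehyde | O=C[C@@]1(CCC(C)=CC1)C(C)(C)[C@H](Br)CC=C | intermediate
12 | (1R)-1-[(3R)-3-bromo-2-methylhex-5-en-2-yl]-4-methylcyclohex-3-ene-1-carboxylic acid | OC(=O)[C@@]1(CCC(C)=CC1)C(C)(C)[C@H](Br)CC=C | intermediate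
13 | (1S,4R,6S)-6-bromo-4-[(3R)-3-bromo-2-methylhex-5-en-2-yl]-1-methyl-2-oxabicyclo[2.2.2]octan-3-one | O=C1O[C@@]2(C)CC[C@@]1(C[C@@H]2Br)C(C)(C)[C@H](Br)CC=C | intermediate
14 | (1S,4R,6S)-6-bromo-4-[(3R)-3-bromo-2-methylhex-5-en-2-yl]-1,3-dimethyl-2-oxabicyclo[2.2.2]octan-3-ol, bicyclic hemiketal, either C3 epimer | CC1(O)O[C@@]2(C)CC[C@@]1(C[C@@H]2Br)C(C)(C)[C@H](Br)CC=C | intermediate
15 | 1-[(1R,3S,4S)-3-bromo-1-[(3R)-3-bromo-2-methylhex-5-en-2-yl]-4-hydroxy-4-methylcyclohexyl]ethan-1-one | CC(=O)[C@]1(C([C@@H](CC=C)Br)(C)C)CC[C@](C)(O)[C@@H](Br)C1 | intermediate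
16 | 1-[(1R,3S,4S)-3-bromo-1-[(3R)-3-bromo-2-methylhex-5-en-2-yl]-4-chloro-4-methylcyclohexyl]ethan-1-one | CC(=O)[C@]1(C([C@@H](CC=C)Br)(C)C)CC[C@](C)(Cl)[C@@H](Br)C1 | intermediate
17 | 1-[(1R,3S,4S)-3-bromo-1-[(3R)-3-bromo-2-methylhex-5-en-2-yl]-4-chloro-4-methylcyclohexyl]ethenyl trifluoromethanesulfonate | C=C(OS(=O)(=O)C(F)(F)F)[C@]1(C([C@@H](CC=C)Br)(C)C)CC[C@](C)(Cl)[C@@H](Br)C1 | intermediate
18 | 1-[(1R,3S,4S)-3-bromo-1-[(3R)-3-bromo-5,6-dihydroxy-2-methylhexan-2-yl]-4-chloro-4-methylcyclohexyl]ethenyl trifluoromethanesulfonate, either carbinol epimer | C=C(OS(=O)(=O)C(F)(F)F)[C@]1(C([C@@H](CC(O)CO)Br)(C)C)CC[C@](C)(Cl)[C@@H](Br)C1 | intermediate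
19 | (3R)-3-bromo-4-[(1R,3S,4S)-3-bromo-4-chloro-4-methyl-1-{1-[(trifluoromethanesulfonyl)oxy]ethenyl}cyclohexyl]-4-methylpentanal | C=C(OS(=O)(=O)C(F)(F)F)[C@]1(C([C@@H](CC=O)Br)(C)C)CC[C@](C)(Cl)[C@@H](Br)C1 | intermediate
20 | dichloro{1-[(1R,3S,4S)-3-bromo-1-[(3R)-3-bromo-2-methyl-5-oxopentan-2-yl]-4-chloro-4-methylcyclohexyl]ethenyl}chromium(III) | C=C([Cr](Cl)Cl)[C@]1(C([C@@H](CC=O)Br)(C)C)CC[C@](C)(Cl)[C@@H](Br)C1 | intermediate
21 | (2R,4R,6S,8S,9S)-4,8-dibromo-9-chloro-5,5,9-trimethyl-1-methylidenespiro[5.5]undecan-2-ol (CNP0150021.1) | C=C1[C@H](O)C[C@@H](Br)C(C)(C)[C@]12CC[C@](C)(Cl)[C@@H](Br)C2 | target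

## Step count and risks

Total step count: 15. Longest linear sequence: 15 steps (1 to 21); 6 and 10 enter as purchased reagents.

The three steps most likely to fail:

Step 8. The cycloaddition creates two adjacent quaternary carbons from an α-tert-alkyl enal, so it may be slow, and the catalyst may control the enal face poorly, which would give the C6 epimer. The fallback sets out from 9. The cycloaddition with isoprene is promoted by the stronger, achiral Lewis acid Me2AlCl (CH2Cl2, −78 to −20 °C) and should give 11 together with its C6 epimer, (1S)-1-[(3R)-3-bromo-2-methylhex-5-en-2-yl]-4-methylcyclohex-3-ene-1-carbaldehyde F1. Because C4 is already a single enantiomer, the two are diastereomers and are separated by preparative chromatography. The route is rejoined at 11, with substrate-independent reactivity and diastereomer separation in place of catalyst control.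

Step 15. Facial selectivity at C2 in the ring closure may be poor, and some β-elimination of HBr from the aldehyde may compete. The fallback sets out from 19. The cyclisation is run as in step 15, and the mixture of 21 and its C2 epimer, (2S,4R,6S,8S,9S)-4,8-dibromo-9-chloro-5,5,9-trimethyl-1-methylidenespiro[5.5]undecan-2-ol F2, is oxidised with Dess–Martin periodinane (NaHCO3, CH2Cl2) to the cross-conjugated enone (4R,6S,8S,9S)-4,8-dibromo-9-chloro-5,5,9-trimethyl-1-methylidenespiro[5.5]undecan-2-one F3. Reagent-controlled 1,2-reduction ((S)-Me-CBS oxazaborolidine, catecholborane, toluene, −78 °C, with the alkenyl group as the large substituent) should then return to the route at 21. Stereocontrol at C2 is thereby moved from the C–C bond formation to a ketone reduction.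

Step 12. Ionisation of the tertiary alcohol may be slow because of the inductive effect of the vicinal bromine, with competing E1 dehydration or loss of the trans relationship. The fallback sets out from 13. The tertiary alkyl–oxygen bond of the lactone is cleaved directly with TiCl4 (CH2Cl2, −78 to 0 °C; carboxylate as the leaving group, bromine participation, net retention) to give (1R,3S,4S)-3-bromo-1-[(3R)-3-bromo-2-methylhex-5-en-2-yl]-4-chloro-4-methylcyclohexane-1-carboxylic acid F4. Oxalyl chloride with catalytic DMF converts it into (1R,3S,4S)-3-bromo-1-[(3R)-3-bromo-2-methylhex-5-en-2-yl]-4-chloro-4-methylcyclohexane-1-carbonyl chloride F5, and Me2CuLi (Et2O, −78 °C) transfers one methyl group to give 16, where the route is rejoined.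

## Further compounds

F1 | step 8 | (1S)-1-[(3R)-3-bromo-2-methylhex-5-en-2-yl]-4-methylcyclohex-3-ene-1-carbaldehyde | O=C[C@]1(CCC(C)=CC1)C(C)(C)[C@H](Br)CC=C
F2 | step 15 | (2S,4R,6S,8S,9S)-4,8-dibromo-9-chloro-5,5,9-trimethyl-1-methylidenespiro[5.5]undecan-2-ol | C=C1[C@@H](O)C[C@@H](Br)C(C)(C)[C@]12CC[C@](C)(Cl)[C@@H](Br)C2
F3 | step 15 | (4R,6S,8S,9S)-4,8-dibromo-9-chloro-5,5,9-trimethyl-1-methylidenespiro[5.5]undecan-2-one | C=C1C(=O)C[C@@H](Br)C(C)(C)[C@]12CC[C@](C)(Cl)[C@@H](Br)C2
F4 | step 12 | (1R,3S,4S)-3-bromo-1-[(3R)-3-bromo-2-methylhex-5-en-2-yl]-4-chloro-4-methylcyclohexane-1-carboxylic acid | OC(=O)[C@]1(C([C@@H](CC=C)Br)(C)C)CC[C@](C)(Cl)[C@@H](Br)C1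
F5 | step 12 | (1R,3S,4S)-3-bromo-1-[(3R)-3-bromo-2-methylhex-5-en-2-yl]-4-chloro-4-methylcyclohexane-1-carbonyl chloride | ClC(=O)[C@]1(C([C@@H](CC=C)Br)(C)C)CC[C@](C)(Cl)[C@@H](Br)C1
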